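## Retrosynthetic overview

1. Numbering (isoflavone style): pyranone O1, C2, C3, C4(=O); ring A C4a–C8a; ring B C1'–C6', furan oxygen on C2'. The plan rests on C4a of ring A. It sits between C8a (bearing O1) and C5 (bearing oxygen), and the other neighbour of C8a, C8, is blocked by the dihydropyran CH2. Once O1 is bound to C2 as an aryl ether, C4a–H is the only free position ortho to that ether, is acidified by two flanking oxygens, and lies over a carbonyl placed on C3.
2. Last skeletal bond: C4–C4a. A lithium amide lithiates C4a–H and the aryllithium attacks a C3 diethylcarboxamide, which closes the pyranone. Only two ether cleavages follow.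
3. The C2–O1 ether comes from a 2-bromofuro[2,3-f]chromene-3-carboxamide (ring B, furan, chromene) and 7-methoxy-2,2-dimethylchroman-5-ol (ring A, dihydropyran).
4. The furan comes from 2,2-dimethylchromene-5,8-dione and an enaminoester, an annulation that leaves the 5'-OH as the only free hydroxyl. The chromene comes from an aryl propargyl ether. The dihydropyran comes from a 2-prenylresorcinol made by lithiation between two MOM ethers.
5. Ring order: chromene, then furan (fragment B); dihydropyran (fragment A); pyranone last.

Key step: step 13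

Remark 1: the 5'-oxygen is carried as a methoxymethyl (MOM) ether, because an aryl silyl ether would be exchanged with the phenoxide in the hot, basic ether-forming step 12.
Remark 2: fragment B compounds are named as 7H-furo[2,3-f]chromenes (O1, C2, C3, C3a, C4, C5, C5a, O6, C7, C8, C9, C9a, C9b); their C2, C3, C4 and C5 become C2, C3, C6' and C5' of the target.

## Route

Step 1
Reactants: 1 2,5-dimethoxybenzaldehyde
Product: 3 2,5-dimethoxyphenol, via 2,5-dimethoxyphenyl formate 2 (not isolated)
Conditions: mCPBA, CH2Cl2, 0 °C to rt; aq NaHCO3 wash, evaporate; then K2CO3 (cat.), MeOH, rt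
Reagents that add atoms: mCPBA, OOC(=O)c1cccc(Cl)c1
Why: Baeyer–Villiger oxidation of an electron-rich benzaldehyde (Dakin-type outcome): the dimethoxyphenyl group migrates to oxygen in the peracid adduct to give formate 2, and carbonate-catalysed transesterification with methanol then frees the phenol without touching the methyl ethers.

Step 2
Reactants: 3 2,5-dimethoxyphenol; 4 3-chloro-3-methylbut-1-yne
Product: 5 1,4-dimethoxy-2-[(2-methylbut-3-yn-2-yl)oxy]benzene
Conditions: DBU, CuCl2·2H2O (1 mol %), MeCN, 0 °C
Reagents that add atoms: none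
Why: Copper-catalysed O-alkylation of a phenol with a tertiary propargylic chloride is the standard way to aryl 1,1-dimethylpropargyl ethers, and at 0 °C neither elimination of 4 nor premature rearrangement should interfere.

Step 3
Reactants: 5 1,4-dimethoxy-2-[(2-methylbut-3-yn-2-yl)oxy]benzene
Product: 8 5,8-dimethoxy-2,2-dimethyl-2H-chromene, via allenylphenol 6 (not isolated), via ortho-quinone methide 7 (not isolated)
Conditions: N,N-diethylaniline, 190 °C
Reagents that add atoms: none
Why: Aromatic propargyl Claisen rearrangement: the [3,3] shift can reach only the single free ortho carbon (the other bears OMe), and allenylphenol 6 goes on by 1,5-hydrogen shift to quinone methide 7 and by oxa-6π electrocyclisation to the 2,2-dimethylchromene.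

Step 4
Reactants: 8 5,8-dimethoxy-2,2-dimethyl-2H-chromene
Product: 9 2,2-dimethyl-2H-chromene-5,8-dione
Conditions: (NH4)2Ce(NO3)6 (2.2 equiv), MeCN–H2O, 0 °C, short contact
Reagents that add atoms: water, O
Why: Oxidative demethylation of a 1,4-dimethoxyarene by tetravalent cerium: two one-electron oxidations with ipso attack of water expel both methanols, and brief exposure at 0 °C should leave the chromene alkene alone.

Step 5
Reactants: 9 2,2-dimethyl-2H-chromene-5,8-dione; 10 ethyl (E)-3-(dimethylamino)acrylate
Product: 12 ethyl 5-hydroxy-7,7-dimethyl-7H-furo[2,3-f]chromene-3-carboxylate, via hydroquinone adduct 11 (not isolated)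
Conditions: AcOH, rt
Reagents that add atoms: none
Why: Benzofuran variant of the Nenitzescu reaction: the enamine carbon of 10 adds in Michael fashion to C6 of 9, the β-carbon of the C8 enone (the C5 carbonyl is deactivated as a vinylogous ester of the ring oxygen on C8a), and in adduct 11 the C5 hydroxyl closes on the protonated enamine carbon with loss of dimethylamine, which leaves the future 5'-OH as the only free hydroxyl.

Step 6
Reactants: 12 ethyl 5-hydroxy-7,7-dimethyl-7H-furo[2,3-f]chromene-3-carboxylate
Product: 13 N,N-diethyl-5-hydroxy-7,7-dimethyl-7H-furo[2,3-f]chromene-3-carboxamide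
Conditions: Et2NH, AlMe3 (3.5 equiv each), toluene, 0 °C to 80 °C
Reagents that add atoms: diethylamine, CCNCC
Why: Weinreb aminolysis: the dimethylaluminium amide made from AlMe3 and Et2NH converts the ethyl ester directly into the tertiary amide, one extra equivalent being taken up by the phenol as its aluminium phenoxide.

Step 7
Reactants: 13 N,N-diethyl-5-hydroxy-7,7-dimethyl-7H-furo[2,3-f]chromene-3-carboxamide
Product: 14 N,N-diethyl-5-(methoxymethoxy)-7,7-dimethyl-7H-furo[2,3-f]chromene-3-carboxamide
Conditions: MOMCl, iPr2NEt, CH2Cl2, 0 °C to rt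
Reagents that add atoms: chloromethyl methyl ether (MOMCl), COCCl
Why: Base-mediated O-alkylation of the phenol with a chloromethyl ether gives an acetal that withstands phenoxide, phosphate base and lithium amides in the steps ahead.

Step 8
Reactants: 14 N,N-diethyl-5-(methoxymethoxy)-7,7-dimethyl-7H-furo[2,3-f]chromene-3-carboxamide
Product: 16 2-bromo-N,N-diethyl-5-(methoxymethoxy)-7,7-dimethyl-7H-furo[2,3-f]chromene-3-carboxamide, via 2-lithio amide 15 (not isolated)
Conditions: LiN(iPr)2 (1.2 equiv), THF, −78 °C; then BrCl2CCCl2Br, −78 °C to rt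
Reagents that add atoms: 1,2-dibromo-1,1,2,2-tetrachloroethane, BrC(Cl)(Cl)C(Cl)(Cl)Br
Why: Directed ortho metalation: C2–H is the most acidic proton (next to the furan oxygen and ortho to the coordinating diethylamide), 2-lithiobenzofurans do not ring-open, and halophilic attack of 15 on the bromine donor delivers bromine without an electrophile that could touch the chromene alkene.

Step 9
Reactants: 17 5-methoxyresorcinol
Product: 18 1-methoxy-3,5-bis(methoxymethoxy)benzene
Conditions: MOMCl (2.5 equiv), iPr2NEt, CH2Cl2, 0 °C to rt
Reagents that add atoms: chloromethyl methyl ether (MOMCl), COCCl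
Why: Double O-alkylation of the two equivalent phenols (acetal protection) places the two strongest directing groups on either side of C2.

Step 10
Reactants: 18 1-methoxy-3,5-bis(methoxymethoxy)benzene; 19 prenyl bromide
Product: 21 5-methoxy-1,3-bis(methoxymethoxy)-2-(3-methylbut-2-en-1-yl)benzene, via aryllithium 20 (not isolated)
Conditions: n-BuLi, TMEDA, THF, 0 °C; then 19, −78 °C to rt
Reagents that add atoms: none
Why: Directed ortho metalation followed by SN2 alkylation: n-BuLi is chelated by both MOM ethers and removes the proton between them in preference to those next to the weaker OMe director, and aryllithium 20 is alkylated at the primary carbon of prenyl bromide.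

Step 11
Reactants: 21 5-methoxy-1,3-bis(methoxymethoxy)-2-(3-methylbut-2-en-1-yl)benzene
Product: 23 7-methoxy-2,2-dimethylchroman-5-ol, via prenylresorcinol 22 (not isolated)
Conditions: HCl (3 M aq, cat.), MeOH, 50 °C; evaporate; then p-TsOH·H2O (10 mol %), toluene, 80 °C
Reagents that add atoms: none
Why: Acid-catalysed acetal exchange with methanol (formaldehyde is trapped as its dimethyl acetal, away from the electron-rich ring) frees the symmetric resorcinol 22, and Markovnikov protonation of the prenyl alkene with capture of the tertiary cation by either of the two equivalent hydroxyls (intramolecular hydroalkoxylation) can give only one chroman.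

Step 12
Reactants: 16 2-bromo-N,N-diethyl-5-(methoxymethoxy)-7,7-dimethyl-7H-furo[2,3-f]chromene-3-carboxamide; 23 7-methoxy-2,2-dimethylchroman-5-ol
Product: 24 N,N-diethyl-2-[(7-methoxy-2,2-dimethylchroman-5-yl)oxy]-5-(methoxymethoxy)-7,7-dimethyl-7H-furo[2,3-f]chromene-3-carboxamide
Conditions: CuI (10 mol %), picolinic acid (20 mol %), K3PO4, DMSO, 90 °C, argon
Reagents that add atoms: none
Why: Ullmann-type copper-catalysed diaryl ether synthesis with a ligand system suited to ortho-substituted partners, helped by the fact that 16 is a β-bromo-α,β-unsaturated amide, so that addition–elimination by the phenoxide leads to the same ether.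

Step 13
Reactants: 24 N,N-diethyl-2-[(7-methoxy-2,2-dimethylchroman-5-yl)oxy]-5-(methoxymethoxy)-7,7-dimethyl-7H-furo[2,3-f]chromene-3-carboxamide
Product: 27 5-O-methyl-5'-O-(methoxymethyl)formosanatin D, via C4a aryllithium 25 (not isolated), via lithium hemiaminal alkoxide 26 (not isolated)
Conditions: LiN(iPr)2 (3 equiv), THF, −78 °C to 0 °C; then sat. aq NH4Cl
Reagents that add atoms: none
Why: The lithium amide binds to the amide oxygen of 24 and, held there, removes the nearby C4a–H of ring A, which is flanked by the aryloxy oxygen on C8a and the methoxy group on C5, to give aryllithium 25. The carbanion adds to the amide carbonyl in a 6-exo-trig closure (ring atoms C4a, C8a, O1, C2, C3, C4) to give alkoxide 26, which expels lithium diethylamide and leaves the pyranone of 27. The closest known reaction type is the directed remote metalation and anionic cyclisation that turns 2-aryloxybenzamides and aryloxypyridinecarboxamides into xanthones and azaxanthones. No stereocentre is formed in 27, and the carbinol centre of 26 is lost on collapse. The step needs lithiation at C4a rather than at C6–H (also between two oxygens but out of reach of the amide), C6'–H (next to the MOM ether) or the benzylic CH2 on C8 (less acidic, and it would need a seven-membered closure); the ether link has already fixed the angular ring A pattern because C8 is blocked, and since metalation by an amide base is reversible, only the C4a anion is drained by cyclisation. The MOM acetal, the chromene alkene and the dihydropyran have no reaction path with a cold hindered amide base.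

Step 14
Reactants: 27 5-O-methyl-5'-O-(methoxymethyl)formosanatin D
Product: 28 5-O-methylformosanatin D
Conditions: HCl (2 M aq, cat.), MeOH–THF, 45 °C
Reagents that add atoms: none
Why: Acid-catalysed acetal exchange with methanol removes the MOM group under conditions commonly applied to flavonoids that bear a 2,2-dimethylchromene, while the aryl methyl ether stays.

Step 15
Reactants: 28 5-O-methylformosanatin D
Product: 30 formosanatin D, via bis(dichloroboryl) ether 29 (not isolated)
Conditions: BCl3 (3 equiv), CH2Cl2, −78 °C to −10 °C; then H2O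
Reagents that add atoms: none
Why: Chelation-controlled Lewis acid demethylation: BCl3 binds between the C4 carbonyl and the peri 5-methoxy oxygen, chloride removes the methyl group, and hydrolysis of boron ester 29 frees both phenols, while the ether bonds of the two pyran rings lack this chelation and should persist at low temperature.

## Compound list

1 | 2,5-dimethoxybenzaldehyde | COc1ccc(OC)c(C=O)c1 | starting material
2 | 2,5-dimethoxyphenyl formate | COc1ccc(OC)c(OC=O)c1 | intermediate (not isolated)
3 | 2,5-dimethoxyphenol | COc1ccc(OC)c(O)c1 | intermediate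
4 | 3-chloro-3-methylbut-1-yne | CC(C)(Cl)C#C | starting material
5 | 1,4-dimethoxy-2-[(2-methylbut-3-yn-2-yl)oxy]benzene | COc1ccc(OC)c(OC(C)(C)C#C)c1 | intermediate
6 | 3,6-dimethoxy-2-(3-methylbuta-1,2-dien-1-yl)phenol | COc1ccc(OC)c(C=C=C(C)C)c1O | intermediate (not isolated)
7 | (6Z)-2,5-dimethoxy-6-(3-methylbut-2-en-1-ylidene)cyclohexa-2,4-dien-1-one | O=C1C(OC)=CC=C(OC)/C1=C/C=C(C)C | intermediate (not isolated)
8 | 5,8-dimethoxy-2,2-dimethyl-2H-chromene | COc1ccc(OC)c2OC(C)(C)C=Cc12 | intermediate
9 | 2,2-dimethyl-2H-chromene-5,8-dione | CC1(C)C=CC2=C(O1)C(=O)C=CC2=O | intermediate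
10 | ethyl (E)-3-(dimethylamino)acrylate | CCOC(=O)/C=C/N(C)C | starting material
11 | ethyl 2-(5,8-dihydroxy-2,2-dimethyl-2H-chromen-6-yl)-3-(dimethylamino)prop-2-enoate (enamine geometry not fixed) | CCOC(=O)C(=CN(C)C)c1cc(O)c2OC(C)(C)C=Cc2c1O | intermediate (not isolated)
12 | ethyl 5-hydroxy-7,7-dimethyl-7H-furo[2,3-f]chromene-3-carboxylate | CCOC(=O)c1coc2c1cc(O)c1OC(C)(C)C=Cc12 | intermediate
13 | N,N-diethyl-5-hydroxy-7,7-dimethyl-7H-furo[2,3-f]chromene-3-carboxamide | CCN(CC)C(=O)c1coc2c1cc(O)c1OC(C)(C)C=Cc12 | intermediate
14 | N,N-diethyl-5-(methoxymethoxy)-7,7-dimethyl-7H-furo[2,3-f]chromene-3-carboxamide | CCN(CC)C(=O)c1coc2c1cc(OCOC)c1OC(C)(C)C=Cc12 | intermediate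
15 | 2-lithio derivative of 14 | CCN(CC)C(=O)c1c([Li])oc2c1cc(OCOC)c1OC(C)(C)C=Cc12 | intermediate (not isolated)
16 | 2-bromo-N,N-diethyl-5-(methoxymethoxy)-7,7-dimethyl-7H-furo[2,3-f]chromene-3-carboxamide | CCN(CC)C(=O)c1c(Br)oc2c1cc(OCOC)c1OC(C)(C)C=Cc12 | intermediate
17 | 5-methoxyresorcinol | COc1cc(O)cc(O)c1 | starting material
18 | 1-methoxy-3,5-bis(methoxymethoxy)benzene | COCOc1cc(OC)cc(OCOC)c1 | intermediate
19 | prenyl bromide (1-bromo-3-methylbut-2-ene) | CC(C)=CCBr | starting material
20 | [4-methoxy-2,6-bis(methoxymethoxy)phenyl]lithium | COCOc1cc(OC)cc(OCOC)c1[Li] | intermediate (not isolated)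
21 | 5-methoxy-1,3-bis(methoxymethoxy)-2-(3-methylbut-2-en-1-yl)benzene | COCOc1cc(OC)cc(OCOC)c1CC=C(C)C | intermediate
22 | 5-methoxy-2-(3-methylbut-2-en-1-yl)benzene-1,3-diol | COc1cc(O)c(CC=C(C)C)c(O)c1 | intermediate (not isolated)
23 | 7-methoxy-2,2-dimethylchroman-5-ol | COc1cc(O)c2CCC(C)(C)Oc2c1 | intermediate
24 | N,N-diethyl-2-[(7-methoxy-2,2-dimethylchroman-5-yl)oxy]-5-(methoxymethoxy)-7,7-dimethyl-7H-furo[2,3-f]chromene-3-carboxamide (key-step precursor) | CCN(CC)C(=O)c1c(Oc2cc(OC)cc3OC(C)(C)CCc23)oc2c1cc(OCOC)c1OC(C)(C)C=Cc12 | intermediate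
25 | 24 lithiated at chroman C6 (the future C4a) | CCN(CC)C(=O)c1c(Oc2c([Li])c(OC)cc3OC(C)(C)CCc23)oc2c1cc(OCOC)c1OC(C)(C)C=Cc12 | intermediate (not isolated)
26 | lithium alkoxide of the C4 diethylamino carbinol (racemic, centre lost on collapse) | CCN(CC)C1(O[Li])c2c(OC)cc3OC(C)(C)CCc3c2Oc2oc3c4C=CC(C)(C)Oc4c(OCOC)cc3c12 | intermediate (not isolated)
27 | 5-O-methyl-5'-O-(methoxymethyl)formosanatin D (coumaronochromone with 5-OMe, 5'-OCH2OMe, dihydropyran on C7/C8, pyran on C3'/C4'; key-step product) | O=c1c2c(OC)cc3OC(C)(C)CCc3c2oc2oc3c4C=CC(C)(C)Oc4c(OCOC)cc3c12 | intermediate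
28 | 5-O-methylformosanatin D | O=c1c2c(OC)cc3OC(C)(C)CCc3c2oc2oc3c4C=CC(C)(C)Oc4c(O)cc3c12 | intermediate
29 | 5,5'-bis-O-(dichloroboryl)formosanatin D | O=c1c2c(OB(Cl)Cl)cc3OC(C)(C)CCc3c2oc2oc3c4C=CC(C)(C)Oc4c(OB(Cl)Cl)cc3c12 | intermediate (not isolated)
30 | formosanatin D (no stereocentres) | CC1(C)C=Cc2c(c(O)cc3c2oc2oc4c5c(cc(O)c4c(=O)c23)OC(C)(C)CC5)O1 | target

## Step count and risks

Total steps: 15. Longest linear sequence: 12 (steps 1–8, then 12–15). Fragment A takes 3 steps (9–11).

**Step 13 (key step).** The lithium diethylamide set loose by the cyclisation, or the base itself, may add to C2. That would expel the aryloxide from the precursor or open the newly formed pyranone. Metalation may also stall at sites that cannot cyclise.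

The fallback makes the same C4–C4a bond by an electrophilic path. It sets out from 24.
- Tf2O and 2-fluoropyridine in CH2Cl2 at −78 °C to 0 °C convert the diethylamide into the O-triflyl iminium triflate F1.
- Ring A of F1 attacks through C4a, which is ortho to O1, ortho to OMe, para to the dihydropyran oxygen, and the only free ortho position. This Vilsmeier–Haack-type intramolecular acylation gives the cyclic C4 diethyliminium triflate F2.
- Warm aqueous NaHCO3 hydrolyses F2 to 27, where the route is rejoined.

**Step 12.** Coupling between two ortho-substituted partners may be slow. Protodebromination or hydrolysis of the C2–Br bond could then overtake C–O bond formation.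

The fallback replaces the catalysed coupling by an uncatalysed substitution on a better leaving group. It sets out from 14.
- 14 is lithiated as in step 8 (15) and quenched with N-fluorobenzenesulfonimide to give 2-fluoro-N,N-diethyl-5-(methoxymethoxy)-7,7-dimethyl-7H-furo[2,3-f]chromene-3-carboxamide F3.
- Addition–elimination of 23 on F3 with Cs2CO3 in DMF at about 50 °C gives 24, where the route is rejoined.

**Step 5.** Conjugate addition at C7 may compete with addition at C6. Redox exchange between the hydroquinone adduct and unreacted quinone may also divert material.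

The fallback avoids the quinone and fixes the regiochemistry by electrophilic aromatic substitution. It sets out from 8.
- Vilsmeier–Haack formylation (POCl3, DMF) should go to C6, which is ortho to the 5-OMe and para to the ring oxygen, to give 5,8-dimethoxy-2,2-dimethyl-2H-chromene-6-carbaldehyde F4.
- BCl3 at −78 °C removes only the methyl ether chelated to the aldehyde, giving 5-hydroxy-8-methoxy-2,2-dimethyl-2H-chromene-6-carbaldehyde F5.
- Ethyl diazoacetate with catalytic HBF4·OEt2 (aryl shift, then hemiacetal closure) gives ethyl 2-hydroxy-5-methoxy-7,7-dimethyl-2,3-dihydro-7H-furo[2,3-f]chromene-3-carboxylate F6.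
- A trace of p-TsOH dehydrates F6 to ethyl 5-methoxy-7,7-dimethyl-7H-furo[2,3-f]chromene-3-carboxylate F7.
- Aminolysis as in step 6 gives N,N-diethyl-5-methoxy-7,7-dimethyl-7H-furo[2,3-f]chromene-3-carboxamide F8.
- NaSEt in DMF at 120 °C cleaves the methyl ether by SN2 attack (the chromene and the tertiary amide are stable to base) and gives 13, where the route is rejoined.

## Further compounds

F1 | step 13 | O-triflyl iminium triflate of 24 | CC[N+](CC)=C(OS(=O)(=O)C(F)(F)F)c1c(Oc2cc(OC)cc3OC(C)(C)CCc23)oc2c1cc(OCOC)c1OC(C)(C)C=Cc12.[O-]S(=O)(=O)C(F)(F)F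
F2 | step 13 | cyclic C4 diethyliminium triflate (iminium analogue of 27) | CC[N+](CC)=C1c2c(OC)cc3OC(C)(C)CCc3c2Oc2oc3c4C=CC(C)(C)Oc4c(OCOC)cc3c12.[O-]S(=O)(=O)C(F)(F)F
F3 | step 12 | 2-fluoro-N,N-diethyl-5-(methoxymethoxy)-7,7-dimethyl-7H-furo[2,3-f]chromene-3-carboxamide | CCN(CC)C(=O)c1c(F)oc2c1cc(OCOC)c1OC(C)(C)C=Cc12
F4 | step 5 | 5,8-dimethoxy-2,2-dimethyl-2H-chromene-6-carbaldehyde | COc1cc(C=O)c(OC)c2C=CC(C)(C)Oc12
F5 | step 5 | 5-hydroxy-8-methoxy-2,2-dimethyl-2H-chromene-6-carbaldehyde | COc1cc(C=O)c(O)c2C=CC(C)(C)Oc12
F6 | step 5 | ethyl 2-hydroxy-5-methoxy-7,7-dimethyl-2,3-dihydro-7H-furo[2,3-f]chromene-3-carboxylate (mixture of diastereomers, both centres lost on dehydration) | CCOC(=O)C1C(O)Oc2c1cc(OC)c1OC(C)(C)C=Cc12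
F7 | step 5 | ethyl 5-methoxy-7,7-dimethyl-7H-furo[2,3-f]chromene-3-carboxylate | CCOC(=O)c1coc2c1cc(OC)c1OC(C)(C)C=Cc12
F8 | step 5 | N,N-diethyl-5-methoxy-7,7-dimethyl-7H-furo[2,3-f]chromene-3-carboxamide | CCN(CC)C(=O)c1coc2c1cc(OC)c1OC(C)(C)C=Cc12
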